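The flavanone is cut at C2–C3 of ring C. The key precursor is an achiral α-diazoketone on ring A whose ortho phenol oxygen (future O1) carries ring B as a benzyl ether. A chiral dirhodium carboxylate turns the diazo carbon (future C3) into a carbenoid that inserts into one of the two enantiotopic C–H bonds of the OCH2 group (future C2), a position activated at once by O1 and by the electron-rich ring B. One operation therefore closes ring C, forms C2–C3 and sets the only stereocentre. Geranyl is placed on phloroacetophenone at the start, phenols travel as silyl ethers, and buffered fluoride liberates the target without touching C2.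

Key step: step 8

Assumption: one enantiomer of the catalyst Rh2(PTTL)4 (dirhodium tetrakis[N-phthaloyl-tert-leucinate]) is taken to deliver the (2S)-flavanone; a pilot run shows which of the two to use.

Abbreviations: TBS = tert-butyldimethylsilyl; geranyl = (2E)-3,7-dimethylocta-2,6-dien-1-yl.

Step 1
Reactants: 1 2',4',6'-trihydroxyacetophenone (phloroacetophenone); 2 geranyl bromide
Product: 3 1-(3-geranyl-2,4,6-trihydroxyphenyl)ethanone
Conditions: K2CO3, acetone, reflux
Reagents that add atoms: none
Why: Base-mediated C-alkylation of the ambident phloroglucinol-type phenoxide by an allylic bromide (SN2, so the E-alkene is kept); the two free ring carbons of 1 are equivalent, so only one mono-C-geranyl isomer can form, and O-alkylated or doubly alkylated material is removed by chromatography.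

Step 2
Reactants: 3 1-(3-geranyl-2,4,6-trihydroxyphenyl)ethanone
Product: 4 1-[3-geranyl-2,6-dihydroxy-4-(TBS-oxy)phenyl]ethanone
Conditions: TBSCl (1.05 equiv), imidazole, CH2Cl2, 0 °C
Reagents that add atoms: tert-butyldimethylsilyl chloride, CC(C)(C)[Si](C)(C)Cl
Why: Silyl ether formation; the 4-hydroxyl, para to the acetyl group, is the most acidic and takes no part in the hydrogen bond to the carbonyl, so one equivalent of TBSCl should silylate it first.

Step 3
Reactants: 5 3,4-dihydroxy-5-methoxybenzaldehyde (5-hydroxyvanillin)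
Product: 6 3,4-bis(TBS-oxy)-5-methoxybenzaldehyde
Conditions: TBSCl (2.4 equiv), imidazole, DMF, rt
Reagents that add atoms: tert-butyldimethylsilyl chloride, CC(C)(C)[Si](C)(C)Cl
Why: Imidazole-promoted silyl ether formation at both phenols, the aldehyde being inert under these conditions.

Step 4
Reactants: 6 3,4-bis(TBS-oxy)-5-methoxybenzaldehyde
Product: 7 [3,4-bis(TBS-oxy)-5-methoxyphenyl]methanol
Conditions: NaBH4, THF/MeOH, 0 °C
Reagents that add atoms: none
Why: Hydride reduction of the aldehyde to the benzylic alcohol, which aryl silyl ethers tolerate at 0 °C.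

Step 5
Reactants: 4 1-[3-geranyl-2,6-dihydroxy-4-(TBS-oxy)phenyl]ethanone; 7 [3,4-bis(TBS-oxy)-5-methoxyphenyl]methanol
Product: 8 1-[6-{[3,4-bis(TBS-oxy)-5-methoxyphenyl]methoxy}-4-(TBS-oxy)-3-geranyl-2-hydroxyphenyl]ethanone
Conditions: PPh3, DIAD, THF, 0 °C to rt (1.0 equiv of 7)
Reagents that add atoms: none
Why: Mitsunobu etherification under neutral conditions that spare the aryl silyl ethers; of the two ortho hydroxyls, the one flanked by acetyl and geranyl is the more hindered and the one held in the hydrogen bond to the carbonyl, so alkylation should occur on the other, and one equivalent of 7 limits double alkylation.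

Step 6
Reactants: 8 1-[6-{[3,4-bis(TBS-oxy)-5-methoxyphenyl]methoxy}-4-(TBS-oxy)-3-geranyl-2-hydroxyphenyl]ethanone
Product: 9 1-[6-{[3,4-bis(TBS-oxy)-5-methoxyphenyl]methoxy}-2,4-bis(TBS-oxy)-3-geranylphenyl]ethanone
Conditions: TBSOTf, 2,6-lutidine, CH2Cl2, 0 °C
Reagents that add atoms: tert-butyldimethylsilyl trifluoromethanesulfonate, CC(C)(C)[Si](C)(C)OS(=O)(=O)C(F)(F)F
Why: Silylation of the remaining hindered, hydrogen-bonded phenol needs the more reactive silyl triflate, while 2,6-lutidine is too weak a base to turn the methyl ketone into its silyl enol ether at 0 °C.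

Step 7
Reactants: 9 1-[6-{[3,4-bis(TBS-oxy)-5-methoxyphenyl]methoxy}-2,4-bis(TBS-oxy)-3-geranylphenyl]ethanone
Product: 11 2-diazo-1-[6-{[3,4-bis(TBS-oxy)-5-methoxyphenyl]methoxy}-2,4-bis(TBS-oxy)-3-geranylphenyl]ethanone, via trifluoroacetyl diketone 10 (not isolated)
Conditions: LiN(SiMe3)2, THF, −78 °C; CF3CO2CH2CF3, −78 °C; 1 M HCl work-up; then MsN3, Et3N, H2O (1 equiv), MeCN, rt
Reagents that add atoms: mesyl azide, CS(=O)(=O)N=[N+]=[N-] (diazo nitrogens of 11); 2,2,2-trifluoroethyl trifluoroacetate, FC(F)(F)COC(=O)C(F)(F)F (trifluoroacetyl group of 10 only, lost again on the way to 11)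
Why: Detrifluoroacetylative (Regitz-type) diazo transfer, in which the kinetic lithium enolate of the methyl ketone is C-trifluoroacetylated and the resulting 1,3-diketone accepts the diazo group from mesyl azide with loss of the trifluoroacetyl group, giving a terminal α-diazoketone that the plain ketone cannot give directly.

Step 8
Reactants: 11 2-diazo-1-[6-{[3,4-bis(TBS-oxy)-5-methoxyphenyl]methoxy}-2,4-bis(TBS-oxy)-3-geranylphenyl]ethanone
Product: 12 (2S)-2-[3,4-bis(TBS-oxy)-5-methoxyphenyl]-5,7-bis(TBS-oxy)-6-geranylchroman-4-one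
Conditions: Rh2(PTTL)4 (1 mol %, enantiomer as required for the 2S product), CH2Cl2, 4 Å molecular sieves, 0 °C, slow addition of 11
Reagents that add atoms: none
Why: Rh2(PTTL)4 expels N2 from 11 to give an electrophilic rhodium carbenoid at the future C3, which inserts in a concerted, asynchronous, hydride-transfer-like three-centre transition state into one C–H bond of the OCH2Ar group, so that C3 bonds to C2 and the hydrogen ends up on C3. The closest known reaction type is the asymmetric intramolecular C–H insertion of 2-alkoxyaryl α-diazoketones to chroman-4-ones under chiral dirhodium tetracarboxylate catalysis. Ring C is closed as a 1,6-C–H insertion through a six-membered chair-like transition state that contains O1. The only new stereocentre, C2, is set by catalyst control: the two benzylic hydrogens are enantiotopic and the chiral carboxylate pocket selects the one whose replacement gives the 2S configuration (see assumption). The step needs C–H insertion to outrun oxonium-ylide formation with [1,2]-benzyl shift, cyclopropanation and carbenoid dimerisation; the C–H bond is doubly activated (α to O1 and benzylic to the electron-rich ring B), the other ortho oxygen carries a silyl group with no α C–H bond, the geranyl alkenes sit meta to the acyl carbon and cannot reach the carbenoid, and slow addition keeps intermolecular paths down.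

Step 9
Reactants: 12 (2S)-2-[3,4-bis(TBS-oxy)-5-methoxyphenyl]-5,7-bis(TBS-oxy)-6-geranylchroman-4-one
Product: 13 (2S)-2-(3,4-dihydroxy-5-methoxyphenyl)-6-geranyl-5,7-dihydroxychroman-4-one (target)
Conditions: TBAF (4.4 equiv), AcOH (4.4 equiv), THF, 0 °C
Reagents that add atoms: none
Why: Fluoride cleavage of the four aryl silyl ethers, with acetic acid keeping the liberated phenoxides protonated so that the base-induced retro-oxa-Michael ring opening that would racemise C2 cannot start, and with the geranyl alkenes untouched.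

Compound list
1 | 2',4',6'-trihydroxyacetophenone (phloroacetophenone) | CC(=O)c1c(O)cc(O)cc1O | starting material
2 | geranyl bromide, (2E)-1-bromo-3,7-dimethylocta-2,6-diene | BrC/C=C(\C)CCC=C(C)C | starting material
3 | 1-(3-geranyl-2,4,6-trihydroxyphenyl)ethanone | CC(=O)c1c(O)cc(O)c(C/C=C(\C)CCC=C(C)C)c1O | intermediate
4 | 1-[3-geranyl-2,6-dihydroxy-4-(TBS-oxy)phenyl]ethanone | CC(=O)c1c(O)cc(O[Si](C)(C)C(C)(C)C)c(C/C=C(\C)CCC=C(C)C)c1O | intermediate
5 | 3,4-dihydroxy-5-methoxybenzaldehyde (5-hydroxyvanillin) | COc1cc(C=O)cc(O)c1O | starting material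
6 | 3,4-bis(TBS-oxy)-5-methoxybenzaldehyde | COc1cc(C=O)cc(O[Si](C)(C)C(C)(C)C)c1O[Si](C)(C)C(C)(C)C | intermediate
7 | [3,4-bis(TBS-oxy)-5-methoxyphenyl]methanol | COc1cc(CO)cc(O[Si](C)(C)C(C)(C)C)c1O[Si](C)(C)C(C)(C)C | intermediate
8 | 1-[6-{[3,4-bis(TBS-oxy)-5-methoxyphenyl]methoxy}-4-(TBS-oxy)-3-geranyl-2-hydroxyphenyl]ethanone | CC(=O)c1c(OCc2cc(OC)c(O[Si](C)(C)C(C)(C)C)c(O[Si](C)(C)C(C)(C)C)c2)cc(O[Si](C)(C)C(C)(C)C)c(C/C=C(\C)CCC=C(C)C)c1O | intermediate
9 | 1-[6-{[3,4-bis(TBS-oxy)-5-methoxyphenyl]methoxy}-2,4-bis(TBS-oxy)-3-geranylphenyl]ethanone | CC(=O)c1c(OCc2cc(OC)c(O[Si](C)(C)C(C)(C)C)c(O[Si](C)(C)C(C)(C)C)c2)cc(O[Si](C)(C)C(C)(C)C)c(C/C=C(\C)CCC=C(C)C)c1O[Si](C)(C)C(C)(C)C | intermediate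
10 | 4,4,4-trifluoro-1-[6-{[3,4-bis(TBS-oxy)-5-methoxyphenyl]methoxy}-2,4-bis(TBS-oxy)-3-geranylphenyl]butane-1,3-dione | O=C(CC(=O)C(F)(F)F)c1c(OCc2cc(OC)c(O[Si](C)(C)C(C)(C)C)c(O[Si](C)(C)C(C)(C)C)c2)cc(O[Si](C)(C)C(C)(C)C)c(C/C=C(\C)CCC=C(C)C)c1O[Si](C)(C)C(C)(C)C | intermediate (not isolated)
11 | 2-diazo-1-[6-{[3,4-bis(TBS-oxy)-5-methoxyphenyl]methoxy}-2,4-bis(TBS-oxy)-3-geranylphenyl]ethanone | [N-]=[N+]=CC(=O)c1c(OCc2cc(OC)c(O[Si](C)(C)C(C)(C)C)c(O[Si](C)(C)C(C)(C)C)c2)cc(O[Si](C)(C)C(C)(C)C)c(C/C=C(\C)CCC=C(C)C)c1O[Si](C)(C)C(C)(C)C | intermediate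
12 | (2S)-2-[3,4-bis(TBS-oxy)-5-methoxyphenyl]-5,7-bis(TBS-oxy)-6-geranylchroman-4-one | COc1cc([C@@H]2CC(=O)c3c(cc(O[Si](C)(C)C(C)(C)C)c(C/C=C(\C)CCC=C(C)C)c3O[Si](C)(C)C(C)(C)C)O2)cc(O[Si](C)(C)C(C)(C)C)c1O[Si](C)(C)C(C)(C)C | intermediate
13 | (2S)-2-(3,4-dihydroxy-5-methoxyphenyl)-6-geranyl-5,7-dihydroxychroman-4-one | COc1cc([C@@H]2CC(=O)c3c(cc(O)c(C/C=C(\C)CCC=C(C)C)c3O)O2)cc(O)c1O | target

Total step count: 9
Longest linear sequence: 7 steps (steps 1, 2, 5, 6, 7, 8 and 9 from phloroacetophenone; the ring-B branch through steps 3 and 4 joins at step 5 and is equally long)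

The three steps most likely to fail, the riskiest first, each with its fallback:

Risk 1, step 8, the key step: the carbenoid may be captured by the lone pair of the benzylic ether oxygen, giving an oxonium ylide that undergoes a [1,2]-benzyl shift to a benzofuranone, faster than it inserts into the C–H bond; the catalyst may also discriminate poorly between the two enantiotopic hydrogens. The fallback for step 8 sets out from compound 9 and comes back to the route at compound 12; it makes the same C2–C3 bond oxidatively instead of through a carbenoid. DDQ (1.2 equiv) with LiClO4 in 1,2-dichloroethane at 40 °C should abstract hydride from the benzylic ether CH2 next to ring B, ring A being deactivated by its acyl group. The enol of the methyl ketone should then add to the aryloxy-stabilised benzylic cation, an intramolecular cross-dehydrogenative coupling of a benzyl ether with a ketone, which should give racemic 2-[3,4-bis(TBS-oxy)-5-methoxyphenyl]-5,7-bis(TBS-oxy)-6-geranylchroman-4-one F1. Preparative HPLC on an amylose tris(3,5-dimethylphenylcarbamate) phase should then part F1 into compound 12 and its mirror image (2R)-2-[3,4-bis(TBS-oxy)-5-methoxyphenyl]-5,7-bis(TBS-oxy)-6-geranylchroman-4-one F2, which is set aside.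

Risk 2, step 5: the Mitsunobu reaction may discriminate poorly between the two ortho hydroxyls of compound 4, or alkylate both. The fallback for step 5 sets out from compound 1 and comes back to the route at compound 8; it forms the benzyl ether before the geranyl group is present, while the two ortho hydroxyls are still equivalent. TBSCl and imidazole in CH2Cl2 at 0 °C should turn compound 1 into 1-[2,6-dihydroxy-4-(TBS-oxy)phenyl]ethanone F3. Mitsunobu reaction of F3 with alcohol 7 (PPh3, DIAD, THF) should give 1-[2-{[3,4-bis(TBS-oxy)-5-methoxyphenyl]methoxy}-4-(TBS-oxy)-6-hydroxyphenyl]ethanone F4, the second hydroxyl being held back by its hydrogen bond to the carbonyl once the first is etherified. The sodium phenoxide of F4 (NaH, toluene, 0 °C to rt) should then be C-geranylated by geranyl bromide 2 at the ring carbon ortho to the phenoxide oxygen, as tight ion pairs in non-polar solvents favour, which gives compound 8.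

Risk 3, step 7: the ortho silyl group may migrate from the phenol oxygen to the enolate oxygen in the lithium enolate, and C-acylation of the hindered enolate may be sluggish. The fallback for step 7 sets out from compound 9 and comes back to the route at compound 11; it avoids the lithium enolate altogether. Soft enolisation with TMSOTf and Et3N in CH2Cl2 at 0 °C should give the trimethylsilyl enol ether trimethyl({1-[6-{[3,4-bis(TBS-oxy)-5-methoxyphenyl]methoxy}-2,4-bis(TBS-oxy)-3-geranylphenyl]ethenyl}oxy)silane F5. NBS in THF at −78 °C should convert F5 into 2-bromo-1-[6-{[3,4-bis(TBS-oxy)-5-methoxyphenyl]methoxy}-2,4-bis(TBS-oxy)-3-geranylphenyl]ethanone F6, the enol ether being more nucleophilic than the trisubstituted alkenes of the geranyl chain at this temperature. N,N'-ditosylhydrazine and DBU in THF at 0 °C (N-alkylation, then two eliminations of sulfinate) should turn F6 into the diazoketone, compound 11.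

Further compounds
F1 | step 8 | racemic 2-[3,4-bis(TBS-oxy)-5-methoxyphenyl]-5,7-bis(TBS-oxy)-6-geranylchroman-4-one | COc1cc(C2CC(=O)c3c(cc(O[Si](C)(C)C(C)(C)C)c(C/C=C(\C)CCC=C(C)C)c3O[Si](C)(C)C(C)(C)C)O2)cc(O[Si](C)(C)C(C)(C)C)c1O[Si](C)(C)C(C)(C)C
F2 | step 8 | (2R)-2-[3,4-bis(TBS-oxy)-5-methoxyphenyl]-5,7-bis(TBS-oxy)-6-geranylchroman-4-one | COc1cc([C@H]2CC(=O)c3c(cc(O[Si](C)(C)C(C)(C)C)c(C/C=C(\C)CCC=C(C)C)c3O[Si](C)(C)C(C)(C)C)O2)cc(O[Si](C)(C)C(C)(C)C)c1O[Si](C)(C)C(C)(C)C
F3 | step 5 | 1-[2,6-dihydroxy-4-(TBS-oxy)phenyl]ethanone | CC(=O)c1c(O)cc(O[Si](C)(C)C(C)(C)C)cc1O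
F4 | step 5 | 1-[2-{[3,4-bis(TBS-oxy)-5-methoxyphenyl]methoxy}-4-(TBS-oxy)-6-hydroxyphenyl]ethanone | CC(=O)c1c(OCc2cc(OC)c(O[Si](C)(C)C(C)(C)C)c(O[Si](C)(C)C(C)(C)C)c2)cc(O[Si](C)(C)C(C)(C)C)cc1O
F5 | step 7 | trimethyl({1-[6-{[3,4-bis(TBS-oxy)-5-methoxyphenyl]methoxy}-2,4-bis(TBS-oxy)-3-geranylphenyl]ethenyl}oxy)silane | C=C(O[Si](C)(C)C)c1c(OCc2cc(OC)c(O[Si](C)(C)C(C)(C)C)c(O[Si](C)(C)C(C)(C)C)c2)cc(O[Si](C)(C)C(C)(C)C)c(C/C=C(\C)CCC=C(C)C)c1O[Si](C)(C)C(C)(C)C
F6 | step 7 | 2-bromo-1-[6-{[3,4-bis(TBS-oxy)-5-methoxyphenyl]methoxy}-2,4-bis(TBS-oxy)-3-geranylphenyl]ethanone | BrCC(=O)c1c(OCc2cc(OC)c(O[Si](C)(C)C(C)(C)C)c(O[Si](C)(C)C(C)(C)C)c2)cc(O[Si](C)(C)C(C)(C)C)c(C/C=C(\C)CCC=C(C)C)c1O[Si](C)(C)C(C)(C)C
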